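J.Z falls back to J and Z at 9000 s⁻¹, far faster than it gives Q at 36 s⁻¹, so I treat the binding as a pre-equilibrium.

    Z → X (k1 = 3.3 × 10⁻⁵ s⁻¹, Ea1 = 213 kJ mol⁻¹)
    J + Z → D (k2 = 0.036 M⁻¹ s⁻¹, Ea2 = 65.0 kJ mol⁻¹)
    J.Z → Z + Q (k3 = 36 s⁻¹, Ea3 = 54.0 kJ mol⁻¹)
    J + Z ⇌ J.Z (K4 = 50 M⁻¹, k4 = 4.5 × 10⁵ M⁻¹ s⁻¹, Ea4 = 11.0 kJ mol⁻¹, ΔH4 = 6.00 kJ mol⁻¹)
    (constants at 20 °C)

all flasks: J 11 mM; Z 1.1 µM; time 3.0 min

|  | temperature |
|---|---|
| Wednesday's | 20 °C |
| Friday's | 50 °C |
| Saturday's | 35 °C |

- the best flask by amount of Q, in percent of the J charged; "all alike" if 1.5 percentage points covers them all (Wednesday's / Friday's / Saturday's / all alike)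
- amount of Q at the end, in percent of the J charged, Wednesday's
- amount of Q at the end, in percent of the J charged, Friday's
- amount of Q at the end, in percent of the J charged, Saturday's

- all constants are for 20 °C and move with temperature by the activation energies and enthalpies

Z is the catalyst, charged at 0.0100% of J. It turns J into Q through J.Z, but free Z is also lost, by itself to X and with J to D. So free Z feeds both the making of Q and the loss of catalyst, and its amount cancels in their ratio.

I call that ratio the reach: the part of the charged J that the catalyst turns into Q before it is lost, reckoned with J held at its charge, so that the figure can pass the whole charge, and equal to the Q constant times the binding constant times the Z charge, over the sum of the two loss rates on free Z. Friday's reach is 16.9%. Saturday's is 174%, and Wednesday's is 462%.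

But the clock counts too. The pace, the part of J turned in the given time by undamaged catalyst at the starting rate, is 23.0% for Wednesday's, 207% for Friday's and 72.9% for Saturday's.

So Wednesday's is held by pace, and Friday's by reach. J falls as it is used, so I take the J left as the exponential of minus the smaller figure. That gives Q at 20.5% for Wednesday's and 15.6% for Friday's. Saturday's gets 51.8%, more than either. Saturday's pace is 0.419 of its reach, so part of its catalyst goes within the time; I commit to somewhat less for Saturday's, but it stays my best flask.

The forecast says Saturday's, with 20.7%, 15.2% and 48% for Wednesday's, Friday's and Saturday's, on the grounds that “the yield is set by turnover speed against how long Z survives”.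

Q reaches 20.8% in Wednesday's, 15.3% in Friday's and 48.2% in Saturday's, so Saturday's leads. In Friday's, Z goes to X while catalyst lasts: at 1.50 min J.Z is 0.0557% and Z 0.0975% of the catalyst charged, X is 96.1%, and Q stands at 15.3% of the J charged. In Saturday's, J.Z still holds 15.8% and Z 49.9% of the catalyst charged at 3.00 min, while J.Z gives Q. Reach grows with the Z charge, with J, temperature and time held, so a Friday's flask with 1.50 µM of Z should gain 5.1 percentage points. In that flask Q moves by 5 points.

Its constants were drawn at random within sensible limits; the rest is arithmetic.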